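At 12 min the flask asked about is the spring run left standing, so I read its end from the two runs so far.

all flasks: substrate 0.0010 M (fed, over 2.5 s)
- spring: coupling partner 2.5 mM; free catalyst 1 µM; the very flask that is asked about, followed so far; the fed solution adds 0.10 times the starting volume
- noon: coupling partner 2.5 mM; free catalyst 0.67 µM; run made earlier; the fed solution adds 0.10 times the starting volume
- flask: coupling partner 2.50 mM; free catalyst 1.0 µM; the fed solution adds 0.10 times the starting volume; time 12 min

| run | time / min | target / % | isomer of the product / % |
|---|---|---|---|
| spring | 0.417 | 51.8 | 9.1 |
| spring | 1.33 | 56.2 | 41.7 |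
| spring | 2.00 | 47.4 | 52.4 |
| spring | 3.00 | 41.6 | 57.6 |
| spring | 5.00 | 39.6 | 59.6 |
| spring | 6.00 | 39.8 | 59.0 |
| noon | 0.417 | 38.7 | 6.9 |
| noon | 0.667 | 50.0 | 14.7 |
| noon | 1.00 | 56.1 | 26.4 |
| noon | 2.00 | 49.0 | 49.0 |
| noon | 3.00 | 42.6 | 57.2 |
| noon | 5.00 | 40.0 | 59.7 |

(scatter of a reading: 0.3 percentage points)

- which holds at 12 min: what has brought the reaction to rest, or that it has not come to rest (it is still moving / no working catalyst is left / all of the substrate has reacted / the coupling partner has run out first / forward and back rates have come level)
- amount of target at 12 min, in percent of the substrate charged
- amount of isomer of the product at 12 min, in percent of the substrate charged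

- charges are per starting volume, the dose included; the dosed solution carries all of it
- the reaction counts as stopped when no species that holds the substrate changes by six tenths of a point or more over the second half of the time

1. I follow one molecule of substrate: once reacted, it stands as target or as isomer of the product. The spring run at 6.00 min gives, as a reading, 0.403 for the target share, the chance that a reacted molecule stands as target, [target]/([target] + [isomer of the product]).

2. The second way is the noon run, with 0.67 µM of free catalyst against 1 µM. At 5.00 min it gives 0.401, the same share from a different catalyst charge, so I trust it.

3. The two ways part on the sum of target and isomer: 98.8% in the spring run against 99.7% in the noon run. The spring isomer reading dips from 59.6% to 59.0%, with a scatter of 0.3 percentage points per reading, and the spring sum at 5.00 min is 99.2%. I take that last spring sum as the one that misleads, by scatter; the share at 5.00 min is still 0.399.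

4. [coupling partner] starts at 2.50 times the substrate charge, so substrate is the limiting reagent. The noon sum leaves 0.3 points unaccounted, the size of the scatter, so I expect the substrate used up by 12 min. My reckoning is therefore target 40.3% and isomer 59.7%.

5. The forecast says forward and back rates have come level, with target 39.8% and isomer 59.5%, on the ground that “The plateau is therefore an equilibrium”. Its isomer lies below my reckoning, and it names another end.

6. The flask gives: all of the substrate has reacted, with target 40.0% and isomer 60.0%.

    coupling partner + free catalyst ⇌ catalyst intermediate A (K = 3400 M⁻¹, k = 4.70 × 10⁵ M⁻¹ s⁻¹)
    catalyst intermediate A → released group + catalyst intermediate B (k = 180 s⁻¹)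
    catalyst intermediate B ⇌ catalyst intermediate C (K = 29.0, k = 150 s⁻¹)
    substrate + catalyst intermediate C → catalyst intermediate D (k = 70000 M⁻¹ s⁻¹)
    catalyst intermediate D → free catalyst + target (k = 11000 s⁻¹)
    target ⇌ isomer of the product (K = 1.50, k = 0.0140 s⁻¹)

At 12.0 min the flask holds 0% of substrate and 60% of its coupling partner, the relaxation half-life of target and isomer by their own step, both ways together, is 0.495 min, short against 12 min, and the target share in the flask is 0.400. One more flask, with 6.3 × 10⁻⁴ M of coupling partner (0.630 equiv), ends with 0% of coupling partner and 37% of substrate, so the share I read from the spring run gives 25.4% of target, and that flask holds 25.2% of target.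

The readings stem from a simulated flask for an exercise; the scatter is artificial.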